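**Design of a synthesis of 7,5'-dihydroxy-5,6,3',4'-tetramethoxyflavone (20)**

## The problem

Target 20 is an achiral flavone: a 4H-chromen-4-one (rings A and C) carrying a 3-hydroxy-4,5-dimethoxyphenyl group (ring B) at C2. There is no stereocenter, and neither the C2–C1' bond nor the pyranone ring is hard to make in itself. The difficulty is ring A. It is pentasubstituted, with C5-OMe, C6-OMe, C7-OH, C8-H, C8a–O1 and C4a–C4, and its oxygens are differentiated against their natural reactivity: the 7-OH that must stay free is the most easily alkylated, and the 5-OMe peri to the C4 carbonyl is the ether most easily lost to Lewis acids. The pattern therefore cannot be reached by selective demethylation of a 5,6,7-trimethyl ether, and a classical approach must place the acyl carbon C4 at one of two almost equivalent ortho positions of a 3,4,5-trioxygenated phenol. Ring B poses the same protection question on a smaller scale. Groups to respect are the 5-OMe (no BCl3, BBr3 or AlCl3), the C2=C3 bond of the pyranone (reducible, and opened by hot aqueous base), and the two phenols, whose masks must come off without touching four methyl ethers. The feature the plan exploits is that O1 and C4 sit on adjacent ring A carbons, C8a and C4a, whose outer neighbours differ: C5 beside C4a carries a methoxy group, C8 beside C8a carries hydrogen. A C4a–C8a aryne is thus polarised by one flanking methoxy group, and the unit O1, C4(=O), C3, C2 plus ring B is exactly an arylpropiolic acid.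

## Retrosynthesis

**20 to 19.** The two O–H bonds are traced back to benzyl ethers, so two O–CH2Ph bonds are cut. Benzyl is preferred to silyl, which would be lost to fluoride in the key step, and to any group needing a Lewis acid for removal, which would endanger the 5-OMe. The forward reaction, hydrogenolysis, must spare the C2=C3 bond.

**19 to 5 and 16, through 17 and 18.** Three bonds are cut: C8a–O1, C4a–C4 and O1–C2. Aryne 17, formed from o-silylaryl triflate 16, inserts into the C–O bond of arylpropiolic acid 5 to give ynone 18, which closes to 19 in the same flask. The neighbouring cuts (C2–C3 or C3–C4, the condensation routes) leave an o-hydroxyaryl ketone that still contains the whole ring A problem. This cut removes it, because neither new bond to ring A is made by electrophilic substitution. The precursors are two benzene derivatives with one functional handle each. The forward reaction must deliver oxygen to C8a and acyl to C4a, shift the acyl group faster than the aryl anion is protonated, and close ring C in the 6-endo mode.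

**16 to 10, through 14 and 11.** The C–Si and O–Tf bonds are cut, giving back the phenol 10 by way of its N-isopropyl carbamate 11 and the ortho-silylated carbamate 14. The phenol oxygen of 10 is not an atom of the target. It is the leaving group, and it sits on the carbon that becomes C4a. This placement is deliberate: in 10 the oxygen has only one free ortho position, the other being occupied by OMe, so the silyl group can go to one carbon only. An isomeric precursor with the oxygen on the C8a carbon would offer two competing ortho positions.

**10 to 6, through 8 and 7.** The aryl C–O bond (Baeyer–Villiger), two O–Me bonds and one O–Bn bond are cut. Commercial 2,3,4-trihydroxybenzaldehyde 6 already has the 1,2,3,4 substitution. Its formyl group first differentiates the three hydroxyls (the 4-OH para to it is the most acidic) and is then exchanged for oxygen.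

**5 to 1, through 3 and 2.** The C–CO2H bond and the alkyne are cut by Corey–Fuchs homologation and carboxylation of aldehyde 2, the benzyl ether of commercial 3-hydroxy-4,5-dimethoxybenzaldehyde 1. Aldehyde 1 carries the complete ring B pattern.

## Roads not taken

**Alternative 1:** the most obvious route. Cut C2–C3 and O1–C2. Claisen–Schmidt condensation of acetophenone A2 with aldehyde 2 gives chalcone A3, and oxidative cyclisation (I2, DMSO) gives 19. A2 must come from Friedel–Crafts or Fries acetylation of phenol A1, itself made from 2 by Baeyer–Villiger oxidation. In A1 the two ortho positions are nearly equivalent: one lies between OH and OMe, the other between OH and OBn, and each is ortho to the phenol and para to an alkoxy group. The acetyl group is therefore placed where the substrate offers no bias, and the isomeric 5-benzyloxy-6,7-dimethoxy series forms alongside. The chosen plan needs no more steps and decides the same question by structure rather than by separation.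

**Alternative 2:** cut C4–C4a and C3–C4, with carbon monoxide as C4. Carbonylative Sonogashira coupling of iodophenol A4 with alkyne A5 (CO, PdCl2(PPh3)2, amine) would give 18 and then 19. A4 requires iodination of A1 at the same ambiguous position as in Alternative 1. In addition, the iodide is electron-rich and flanked by two oxygens, so oxidative addition is slow, direct coupling without CO competes, and metal-bound cyclisation tends to leak to the aurone. The aryne route uses two components instead of three and no palladium.

**Alternative 3:** a biomimetic polyketide fold. A cinnamoyl-capped triketide chain is closed by Claisen condensation to a phloroglucinol ring A, and the resulting chalcone is cyclised to 5,7-dihydroxyflavone A6. The fold puts oxygen only on C5, C7 and C8a. The C6 oxygen must then be added by oxidation of a ring with little C6/C8 discrimination (persulfate attacks para to the 5-OH, at C8). After that, 5-OH and 6-OH must be methylated while 7-OH stays free, against the acidity order. The key step would build ring A without solving its differentiation, whereas the aryne brings the differentiated oxygens in from the start.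

Key step: step 10

Assumption: flavone numbering (O1, C2–C4, C4a, C5–C8, C8a, C1'–C6') is used for ring atoms of the target and, where stated, for the atoms of precursors that become them; aldehydes 1 and 6 are taken as commercial.

## Route

Step 1
Reactants: 1 3-hydroxy-4,5-dimethoxybenzaldehyde
Product: 2 3-(benzyloxy)-4,5-dimethoxybenzaldehyde
Conditions: BnBr, K2CO3, DMF, rt
Reagents that add atoms: benzyl bromide, BrCc1ccccc1
Why: Williamson etherification of the only phenol; the aldehyde and methyl ethers are inert to carbonate.

Step 2
Reactants: 2 3-(benzyloxy)-4,5-dimethoxybenzaldehyde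
Product: 3 1-(benzyloxy)-5-(2,2-dibromoethenyl)-2,3-dimethoxybenzene
Conditions: CBr4, PPh3, CH2Cl2, 0 °C
Reagents that add atoms: carbon tetrabromide, BrC(Br)(Br)Br
Why: First stage of the Corey–Fuchs reaction, a Wittig-type dibromomethylenation of an aromatic aldehyde by Ph3P=CBr2.

Step 3
Reactants: 3 1-(benzyloxy)-5-(2,2-dibromoethenyl)-2,3-dimethoxybenzene
Product: 5 3-[3-(benzyloxy)-4,5-dimethoxyphenyl]prop-2-ynoic acid, via lithium acetylide 4 (not isolated)
Conditions: n-BuLi (2.2 equiv), THF, −78 °C to 0 °C; CO2, −78 °C to rt; aq. HCl
Reagents that add atoms: carbon dioxide, O=C=O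
Why: Second stage of the Corey–Fuchs reaction (bromine–lithium exchange, Fritsch–Buttenberg–Wiechell rearrangement, deprotonation) should give acetylide 4, which is carboxylated in the same flask; benzyl and methyl ethers tolerate n-BuLi at low temperature.

Step 4
Reactants: 6 2,3,4-trihydroxybenzaldehyde
Product: 7 4-(benzyloxy)-2,3-dihydroxybenzaldehyde
Conditions: BnBr (1.0 equiv), NaHCO3, DMF, 40 °C
Reagents that add atoms: benzyl bromide, BrCc1ccccc1
Why: Williamson alkylation under weak base should select the 4-OH, which is para to the formyl group and the most acidic; the 2-OH is held in a hydrogen bond to the carbonyl and the 3-OH is the least acidic.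

Step 5
Reactants: 7 4-(benzyloxy)-2,3-dihydroxybenzaldehyde
Product: 8 4-(benzyloxy)-2,3-dimethoxybenzaldehyde
Conditions: MeI (excess), K2CO3, DMF, 40 °C
Reagents that add atoms: iodomethane, CI
Why: Exhaustive Williamson methylation of the two remaining phenols; gentle warming overcomes the hydrogen bond of the 2-OH.

Step 6
Reactants: 8 4-(benzyloxy)-2,3-dimethoxybenzaldehyde
Product: 10 4-(benzyloxy)-2,3-dimethoxyphenol, via aryl formate 9 (not isolated)
Conditions: mCPBA, CH2Cl2, rt; then K2CO3 (cat.), MeOH, rt
Reagents that add atoms: 3-chloroperoxybenzoic acid, OOC(=O)c1cccc(Cl)c1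
Why: Baeyer–Villiger (Dakin-type) oxidation; the electron-rich aryl group with ortho and para alkoxy substituents migrates in the Criegee intermediate, and the formate is removed by methanolysis.

Step 7
Reactants: 10 4-(benzyloxy)-2,3-dimethoxyphenol
Product: 11 4-(benzyloxy)-2,3-dimethoxyphenyl propan-2-ylcarbamate
Conditions: iPrNCO, Et3N (cat.), CH2Cl2, rt
Reagents that add atoms: isopropyl isocyanate, CC(C)N=C=O
Why: Base-catalysed addition of a phenol to an isocyanate gives the carbamate that serves as directing group and, later, as an easily cleaved mask.

Step 8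
Reactants: 11 4-(benzyloxy)-2,3-dimethoxyphenyl propan-2-ylcarbamate
Product: 14 4-(benzyloxy)-2,3-dimethoxy-6-(trimethylsilyl)phenyl propan-2-ylcarbamate, via N-silyl carbamate 12 (not isolated), via C-silylated N-silyl carbamate 13 (not isolated)
Conditions: TBSOTf, TMEDA, Et2O, 0 °C to rt; n-BuLi, TMEDA, −78 °C; TMSCl, −78 °C to rt; aq. NaHSO4
Reagents that add atoms: chlorotrimethylsilane, C[Si](C)(C)Cl
Why: In situ N-silylation masks the N–H, and the carbamate then directs ortho-lithiation (directed ortho-metalation) to the only free ortho position, since the other carries OMe. The aryllithium is silylated and the N–Si bond is hydrolysed on acidic work-up.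

Step 9
Reactants: 14 4-(benzyloxy)-2,3-dimethoxy-6-(trimethylsilyl)phenyl propan-2-ylcarbamate
Product: 16 4-(benzyloxy)-2,3-dimethoxy-6-(trimethylsilyl)phenyl trifluoromethanesulfonate, via silylphenol 15 (not isolated)
Conditions: Et2NH, DBU, MeCN, 40 °C; then PhNTf2, rt
Reagents that add atoms: N-phenylbis(trifluoromethanesulfonimide), FC(F)(F)S(=O)(=O)N(c1ccccc1)S(=O)(=O)C(F)(F)F
Why: Base-induced E1cB loss of isopropyl isocyanate, trapped by Et2NH as a urea, frees the phenoxide of 15, which is triflated in the same flask; this is the established one-pot route from ortho-silyl aryl carbamates to o-silylaryl triflates.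

Step 10
Reactants: 5 3-[3-(benzyloxy)-4,5-dimethoxyphenyl]prop-2-ynoic acid, 16 4-(benzyloxy)-2,3-dimethoxy-6-(trimethylsilyl)phenyl trifluoromethanesulfonate
Product: 19 7-(benzyloxy)-2-[3-(benzyloxy)-4,5-dimethoxyphenyl]-5,6-dimethoxy-4H-chromen-4-one, via aryne 17 (not isolated), via ynone 18 (not isolated)
Conditions: 16 (1.5 equiv), CsF (4 equiv), THF, 125 °C, sealed tube
Reagents that add atoms: none
Why: Fluoride attacks silicon of 16 and expels triflate to give aryne 17, whose triple bond joins the carbons that become C4a and C8a; the cesium carboxylate of 5 adds through oxygen to C8a, and the aryl anion left at C4a attacks the neighbouring ester carbonyl through a four-membered transition structure whose collapse with O–acyl cleavage gives the phenoxide of ynone 18, a net insertion of the aryne into the C–O bond of the acid. The closest known reaction type is this same intermolecular C–O addition of carboxylic acids to fluoride-generated arynes, which gives o-hydroxyaryl ketones and, with unsaturated acids, products of subsequent oxa-Michael closure. Ring C then closes by 6-endo-dig oxa-Michael addition of the C8a phenoxide to the ynone β-carbon (C2), and the vinyl anion is protonated at C3 by the proton that the acid delivered. No stereocenter is formed. Regioselectivity of the aryne addition should be secured by the methoxy group on C5: its inductive pull distorts the aryne so that the remote carbon C8a is the more electrophilic and the negative charge develops at C4a beside it, C8a is also the less hindered end, and the C6 and C7 oxygens are too far from the triple bond to override this. Acyl shift over protonation of the aryl anion is favoured by the intramolecular attack, the high temperature and the absence of any proton source other than one equivalent of 5. 6-endo over 5-exo closure is the normal course for 2-hydroxyaryl ynones under metal-free basic conditions, where the phenoxide adds in conjugate fashion to the electron-poor β-carbon. Benzyl and methyl ethers are inert to CsF in THF.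

Step 11
Reactants: 19 7-(benzyloxy)-2-[3-(benzyloxy)-4,5-dimethoxyphenyl]-5,6-dimethoxy-4H-chromen-4-one
Product: 20 7-hydroxy-2-(3-hydroxy-4,5-dimethoxyphenyl)-5,6-dimethoxy-4H-chromen-4-one
Conditions: H2 (1 atm), Pd/C, EtOAc/MeOH, rt
Reagents that add atoms: none
Why: Hydrogenolysis of two aryl benzyl ethers; methyl ethers are untouched and the C2=C3 bond, part of a vinylogous ester, should be reduced much more slowly, so the reaction is stopped once both benzyl groups are gone.

## Compound list

1 | 3-hydroxy-4,5-dimethoxybenzaldehyde | COc1cc(C=O)cc(O)c1OC | starting material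
2 | 3-(benzyloxy)-4,5-dimethoxybenzaldehyde | COc1cc(C=O)cc(OCc2ccccc2)c1OC | intermediate
3 | 1-(benzyloxy)-5-(2,2-dibromoethenyl)-2,3-dimethoxybenzene | COc1cc(C=C(Br)Br)cc(OCc2ccccc2)c1OC | intermediate
4 | lithium [3-(benzyloxy)-4,5-dimethoxyphenyl]ethynide | [Li]C#Cc1cc(OC)c(OC)c(OCc2ccccc2)c1 | intermediate (not isolated)
5 | 3-[3-(benzyloxy)-4,5-dimethoxyphenyl]prop-2-ynoic acid | COc1cc(C#CC(=O)O)cc(OCc2ccccc2)c1OC | intermediate
6 | 2,3,4-trihydroxybenzaldehyde | O=Cc1ccc(O)c(O)c1O | starting material
7 | 4-(benzyloxy)-2,3-dihydroxybenzaldehyde | O=Cc1ccc(OCc2ccccc2)c(O)c1O | intermediate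
8 | 4-(benzyloxy)-2,3-dimethoxybenzaldehyde | COc1c(C=O)ccc(OCc2ccccc2)c1OC | intermediate
9 | 4-(benzyloxy)-2,3-dimethoxyphenyl formate | COc1c(OC=O)ccc(OCc2ccccc2)c1OC | intermediate (not isolated)
10 | 4-(benzyloxy)-2,3-dimethoxyphenol | COc1c(O)ccc(OCc2ccccc2)c1OC | intermediate
11 | 4-(benzyloxy)-2,3-dimethoxyphenyl propan-2-ylcarbamate | COc1c(OC(=O)NC(C)C)ccc(OCc2ccccc2)c1OC | intermediate
12 | 4-(benzyloxy)-2,3-dimethoxyphenyl N-[tert-butyl(dimethyl)silyl]-N-(propan-2-yl)carbamate | COc1c(OC(=O)N(C(C)C)[Si](C)(C)C(C)(C)C)ccc(OCc2ccccc2)c1OC | intermediate (not isolated)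
13 | 4-(benzyloxy)-2,3-dimethoxy-6-(trimethylsilyl)phenyl N-[tert-butyl(dimethyl)silyl]-N-(propan-2-yl)carbamate | COc1c(OC(=O)N(C(C)C)[Si](C)(C)C(C)(C)C)c([Si](C)(C)C)cc(OCc2ccccc2)c1OC | intermediate (not isolated)
14 | 4-(benzyloxy)-2,3-dimethoxy-6-(trimethylsilyl)phenyl propan-2-ylcarbamate | COc1c(OC(=O)NC(C)C)c([Si](C)(C)C)cc(OCc2ccccc2)c1OC | intermediate
15 | 4-(benzyloxy)-2,3-dimethoxy-6-(trimethylsilyl)phenol | COc1c(O)c([Si](C)(C)C)cc(OCc2ccccc2)c1OC | intermediate (not isolated)
16 | 4-(benzyloxy)-2,3-dimethoxy-6-(trimethylsilyl)phenyl trifluoromethanesulfonate | COc1c(OS(=O)(=O)C(F)(F)F)c([Si](C)(C)C)cc(OCc2ccccc2)c1OC | intermediate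
17 | 5-(benzyloxy)-3,4-dimethoxy-1,2-didehydrobenzene (aryne) | COC1=C(OC)C(OCc2ccccc2)=CC#C1 | intermediate (not isolated)
18 | 1-[4-(benzyloxy)-2-hydroxy-5,6-dimethoxyphenyl]-3-[3-(benzyloxy)-4,5-dimethoxyphenyl]prop-2-yn-1-one | COc1cc(C#CC(=O)c2c(O)cc(OCc3ccccc3)c(OC)c2OC)cc(OCc2ccccc2)c1OC | intermediate (not isolated)
19 | 7-(benzyloxy)-2-[3-(benzyloxy)-4,5-dimethoxyphenyl]-5,6-dimethoxy-4H-chromen-4-one | COc1cc(-c2cc(=O)c3c(OC)c(OC)c(OCc4ccccc4)cc3o2)cc(OCc2ccccc2)c1OC | intermediate
20 | 7-hydroxy-2-(3-hydroxy-4,5-dimethoxyphenyl)-5,6-dimethoxy-4H-chromen-4-one | COc1cc(-c2cc(=O)c3c(OC)c(OC)c(O)cc3o2)cc(O)c1OC | target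

## Step count and risk

Total steps: 11. Longest linear sequence: 8 (steps 4 to 11, from 6). The ring B branch (steps 1 to 3) joins at step 10.

**Step 10 (key step).** Four processes could divert it:
- protonation of the aryl anion by acid 5 before the acyl shift, which stops at simple O-arylation;
- decarboxylation of the cesium arylpropiolate at 125 °C;
- conjugate attack of the aryl anion on the triple bond, a six-membered closure, instead of attack at the carbonyl;
- 5-exo rather than 6-endo closure of the phenoxide.

The fallback sets out from 16 and aldehyde 2 and comes back at 19. Aryne insertion into the C–O bond of acetic acid (CsF, THF, 125 °C), the simplest case of the same known reaction and free of the alkyne-related problems, should give 1-[4-(benzyloxy)-2-hydroxy-5,6-dimethoxyphenyl]ethan-1-one F1. Claisen–Schmidt condensation of F1 with 2 (KOH, EtOH, rt) gives (E)-chalcone F2, and oxidative cyclisation (I2 cat., DMSO, 130 °C) gives 19. Ring C is then built by oxa-Michael addition and dehydrogenation instead of from the ynone, while the aryne still fixes the regiochemistry of ring A. F1 and F2 are the same structures as A2 and A3.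

**Step 8.** The likely failures are competing deprotonation at the benzylic CH2 of the 4-benzyloxy group followed by Wittig rearrangement, anionic Fries shift of the carbamoyl group before silylation, or incomplete lithiation of the electron-rich ring. The fallback sets out from 10 and comes back at 16, bypassing steps 7 to 9. Ortho-bromination of the free phenol (NBS, CH2Cl2, low temperature; the para position is blocked) gives 4-(benzyloxy)-6-bromo-2,3-dimethoxyphenol F3. O-silylation with HMDS gives {[4-(benzyloxy)-6-bromo-2,3-dimethoxyphenyl]oxy}(trimethyl)silane F4. Bromine–lithium exchange (n-BuLi, THF, −78 °C) triggers a retro-Brook 1,3-shift of silicon from oxygen to carbon, giving the lithium salt of 15, which is quenched with Tf2O to give 16.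

**Step 11.** Over-reduction of the C2=C3 bond may compete with cleavage of the second benzyl ether. The fallback sets out from 19 and comes back at 20: non-reductive acidolysis with TFA and pentamethylbenzene as benzyl cation scavenger at 40 °C. A protic acid without a chelating Lewis acid should leave all four methyl ethers, including the 5-OMe, intact. No new compound is made.

## Further compounds

F1 | step 10 | 1-[4-(benzyloxy)-2-hydroxy-5,6-dimethoxyphenyl]ethan-1-one | CC(=O)c1c(O)cc(OCc2ccccc2)c(OC)c1OC
F2 | step 10 | (E)-1-[4-(benzyloxy)-2-hydroxy-5,6-dimethoxyphenyl]-3-[3-(benzyloxy)-4,5-dimethoxyphenyl]prop-2-en-1-one | COc1cc(/C=C/C(=O)c2c(O)cc(OCc3ccccc3)c(OC)c2OC)cc(OCc2ccccc2)c1OC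
F3 | step 8 | 4-(benzyloxy)-6-bromo-2,3-dimethoxyphenol | COc1c(O)c(Br)cc(OCc2ccccc2)c1OC
F4 | step 8 | {[4-(benzyloxy)-6-bromo-2,3-dimethoxyphenyl]oxy}(trimethyl)silane | COc1c(O[Si](C)(C)C)c(Br)cc(OCc2ccccc2)c1OC
F0 | step 11 | none | none
A1 | alternative 1 | 3-(benzyloxy)-4,5-dimethoxyphenol | COc1cc(O)cc(OCc2ccccc2)c1OC
A2 | alternative 1 | 1-[4-(benzyloxy)-2-hydroxy-5,6-dimethoxyphenyl]ethan-1-one | CC(=O)c1c(O)cc(OCc2ccccc2)c(OC)c1OC
A3 | alternative 1 | (E)-1-[4-(benzyloxy)-2-hydroxy-5,6-dimethoxyphenyl]-3-[3-(benzyloxy)-4,5-dimethoxyphenyl]prop-2-en-1-one | COc1cc(/C=C/C(=O)c2c(O)cc(OCc3ccccc3)c(OC)c2OC)cc(OCc2ccccc2)c1OC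
A4 | alternative 2 | 5-(benzyloxy)-2-iodo-3,4-dimethoxyphenol | COc1c(I)c(O)cc(OCc2ccccc2)c1OC
A5 | alternative 2 | 1-(benzyloxy)-5-ethynyl-2,3-dimethoxybenzene | COc1cc(C#C)cc(OCc2ccccc2)c1OC
A6 | alternative 3 | 2-[3-(benzyloxy)-4,5-dimethoxyphenyl]-5,7-dihydroxy-4H-chromen-4-one | COc1cc(-c2cc(=O)c3c(O)cc(O)cc3o2)cc(OCc2ccccc2)c1OC
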